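**Analysis of the target**

Conventions: germacrane numbering is used for the ten-membered ring and its appendages. C1–C3 are CH2, C4 is CHMe (C15), C5 is the ketone, C6 is CHOH, C7 is CH, C8 is CH–O(lactone), C9 is CH–OAng, C10 is C(Me)(OH) (C14); C11(=C13H2)–C12(=O) complete the lactone. PMB = 4-methoxybenzyl, TBS = tert-butyldimethylsilyl, TMS = trimethylsilyl, Ang = angeloyl, (Z)-2-methylbut-2-enoyl.

The target 29 is a germacranolide: a ten-membered carbocycle (ring A, C1–C10) trans-fused across C7–C8 to an α-methylene-γ-butyrolactone (ring B: C7, C8, O, C12, C11). It has six stereocentres, (4S,6S,7S,8R,9S,10R). Five are contiguous (C6–C10); C4 stands alone next to the ketone. H7 and H8 are anti (trans-lactone), and the C9 and C10 oxygen atoms are related as the product of an anti addition to an (E)-C9=C10 double bond. The sensitive groups are the exocyclic Michael acceptor, the angelate (isomerises to the tiglate under base or nucleophilic catalysis), the acyloin C5/C6 with two epimerisable α-carbons (C4, C6), and the free C6–OH, which is also γ to C12 and can translactonise. C10–OH lies 1,6 across ring A from the C5 carbonyl, so transannular hemiketal formation and other transannular reactions are possible. The difficulty is a medium ring without any ring double bond or heteroatom to cut at, and contiguous stereocentres that can only be related to each other through the conformation of that ring. The feature the plan rests on: C5(=O)–C6(OH) and C9(OAng)–C10(OH) are two vicinally oxidised two-carbon units on either side of the C7–C8 bond, with C5 and C10 facing each other across ring A. This is the oxidation pattern of a cyclodeca-1,5-diene (C5=C6, C9=C10), the [3,3]-shift product of a 1,2-dialkenylcyclohexane in which C5 and C10 are bonded.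

**Retrosynthetic reasoning**

29 back to 28 and 25. The C6 hydroxyl is unmasked last, and ring B is closed late by oxidation of a C12 allylic alcohol onto C8–OH (C12–O8 bond). The α-methylene lactone is the most fragile group, so it is carried as an allylic ether. C6–O must stay silylated while the lactone closes because it competes for C12.

25 back to 24 and 21. The ester bond at C9 is cut to angelic acid 22. Acylation is placed where C9–OH is the only acylable hydroxyl (C6 silylated, C8 and C12 as PMB ethers, C10 tertiary). Both PMB ethers then fall in one operation.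

21 back to 20 and 18. The C10–O, C9–O and C6–O bonds are traced to the two ring double bonds of triene 18. The C9/C10 diol is the anti-dihydroxylation product of the (E)-C9=C10 alkene (epoxide 20, opened at the tertiary C10 with inversion). The C6–O bond comes from oxidation of the C5=C6 silyl enol ether. The forward reactions must attack the outer faces of both double bonds.

18 back to 15 (key disconnection). The C7–C8 bond is cut and the C5–C10 bond is reconnected, which turns ring A into the cyclohexanol 15 carrying the two alkenyl arms on adjacent carbons. Cutting here removes the medium ring and the C7/C8 stereocentres at once. They become two (E)-alkene geometries, and the ring is a 2,6-dimethylcyclohexanone derivative. The other [3,3] orientation (enolate toward C4) was not used because it needs a cyclohexane substituted on all six carbons.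

15 back to 14, then to 7 and 12. The C5–C6 bond is made by addition of an acetylide to the ketone; the alkyne is the precursor of the (E)-alkene. A slim nucleophile is chosen because the ketone is hindered and enolisable, and because its axial approach fixes the carbinol configuration.

7 back to 5, 4, 2 and 1. The enol ether C8–O bond comes from a vinyl iodide and alcohol 6, C8 from a one-carbon olefination of aldehyde 4, and C9 from formylation of silyl enol ether 2 at the carbon that becomes the quaternary C10. The C4 stereocentre comes from desymmetrisation of the meso ketone 1.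

12 back to 9 and 10, and 9 back to 8 and 6. The C7/C11–C13 arm is a 2-substituted enyne assembled by cross-coupling and etherification.

**Alternatives that were turned down**

Alternative 1: the textbook route cuts C7–C8 in an open chain. The seco aldehyde–allylic bromide A1 would be cyclised by an intramolecular chromium-mediated (CrCl2) Barbier allylation; the C8 alkoxide then lactonises onto the ester. It was turned down because A1 needs C4, C6, C9 and C10 set one by one on a flexible twelve-carbon chain. The ten-membered closure also fights entropy and transannular strain, the C7/C8 relative configuration depends on an uncontrolled macrocyclic transition state, and the route is roughly twice as long.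

Alternative 2: ring-closing metathesis of the seco diene A2 at C2=C3, then hydrogenation. It was turned down for three reasons. Ten-membered rings close poorly by metathesis and tend to oligomerise. All six stereocentres and the lactone would have to be built before the key step, so the step wins nothing. The C2=C3 hydrogenation would have to spare the α-methylene lactone and the angelate, which is not credible.

Alternative 3: oxidative cleavage of the tetrasubstituted C5=C10 double bond of the bicyclic octalin A3 (ozonolysis) to the cyclodecane-5,10-dione A4, then methyl addition at C10. It was turned down for three reasons. A3 still carries the four contiguous stereocentres C6–C9 on a fully substituted six-membered ring. The two ketones of A4 are hard to tell apart and 1,6-diketones of this ring size undergo transannular aldol reaction. The C10 configuration would rest on an unguided addition.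

Key step: step 9

Assumption: the pure cis (meso) isomer of 1 is used, and the antipode of the chiral amine in step 1 is the one that gives (S)-2 (drawn here as S,S; the sense must be confirmed and the other antipode is equally available).

**Route**

Step 1
Reactants: 1 cis-2,6-dimethylcyclohexan-1-one
Product: 2 trimethyl{[(6S)-2,6-dimethylcyclohex-1-en-1-yl]oxy}silane
Conditions: (S,S)-bis(1-phenylethyl)amine, n-BuLi, LiCl, TMSCl (internal quench), THF, −78 °C
Reagents that add atoms: chlorotrimethylsilane, C[Si](C)(C)Cl
Why: Enantiotopic-proton-selective deprotonation of the meso ketone by a chiral lithium amide with internal silyl quench (asymmetric desymmetrisation); the α-carbon that keeps its hydrogen becomes the only stereocentre (later C4), S by the choice of amide antipode.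

Step 2
Reactants: 2 trimethyl{[(6S)-2,6-dimethylcyclohex-1-en-1-yl]oxy}silane
Product: 4 (1R,3S)-1,3-dimethyl-2-oxocyclohexane-1-carbaldehyde, via keto acetal 3 (not isolated)
Conditions: HC(OMe)3, TMSOTf (cat.), CH2Cl2, −78 °C; then 1 M HCl, THF, 0 °C
Reagents that add atoms: trimethyl orthoformate, COC(OC)OC; water, O
Why: Mukaiyama-type addition of the silyl enol ether to the dimethoxycarbenium ion; the electrophile should enter anti to the pseudoaxial ring methyl group (held axial by A(1,2) strain with OTMS), which places the new carbon trans to that methyl and sets the quaternary centre as R. Dilute acid unmasks the aldehyde of 3; the new centre is quaternary and the β-keto aldehyde cannot enolise between the carbonyls.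

Step 3
Reactants: 4 (1R,3S)-1,3-dimethyl-2-oxocyclohexane-1-carbaldehyde
Product: 5 (2R,6S)-2-[(E)-2-iodoethenyl]-2,6-dimethylcyclohexan-1-one
Conditions: CHI3, CrCl2, THF, 0 °C to rt
Reagents that add atoms: iodoform, IC(I)I
Why: Takai olefination; the gem-dichromium species adds only to the aldehyde (the ketone is flanked by a quaternary and a tertiary carbon) and gives the (E)-vinyl iodide, as usual for α-branched aldehydes.

Step 4
Reactants: 5 (2R,6S)-2-[(E)-2-iodoethenyl]-2,6-dimethylcyclohexan-1-one; 6 (4-methoxyphenyl)methanol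
Product: 7 (2R,6S)-2-{(E)-2-[(4-methoxyphenyl)methoxy]ethenyl}-2,6-dimethylcyclohexan-1-one
Conditions: CuI (10 mol%), 3,4,7,8-tetramethyl-1,10-phenanthroline (20 mol%), Cs2CO3, toluene, 80 °C
Reagents that add atoms: none
Why: Copper-catalysed Ullmann-type C–O coupling of a vinyl iodide with an alcohol, which retains the alkene geometry and so gives the (E)-enol ether needed for a pseudo-equatorial C8–O in the key step. The heterogeneous carbonate is not expected to enolise the hindered ketone toward its tertiary α-hydrogen.

Step 5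
Reactants: 8 2,3-dibromoprop-1-ene; 6 (4-methoxyphenyl)methanol
Product: 9 1-{[(2-bromoprop-2-en-1-yl)oxy]methyl}-4-methoxybenzene
Conditions: NaH, THF, 0 °C to rt
Reagents that add atoms: none
Why: Williamson ether synthesis; the alkoxide of 6 displaces the allylic bromide (SN2), the vinylic bromide is inert.

Step 6
Reactants: 9 1-{[(2-bromoprop-2-en-1-yl)oxy]methyl}-4-methoxybenzene; 10 ethynyl(trimethyl)silane
Product: 12 1-methoxy-4-{[(2-methylidenebut-3-yn-1-yl)oxy]methyl}benzene, via silyl enyne 11 (not isolated)
Conditions: Pd(PPh3)2Cl2 (3 mol%), CuI (5 mol%), Et3N, THF, rt; then K2CO3, MeOH, rt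
Reagents that add atoms: none
Why: Sonogashira coupling at the vinylic C–Br bond, then methanolysis of the C–Si bond in the same flask, gives the terminal 2-substituted enyne; no stereocentre is involved.

Step 7
Reactants: 12 1-methoxy-4-{[(2-methylidenebut-3-yn-1-yl)oxy]methyl}benzene; 7 (2R,6S)-2-{(E)-2-[(4-methoxyphenyl)methoxy]ethenyl}-2,6-dimethylcyclohexan-1-one
Product: 14 (1R,2R,6S)-1-(3-{[(4-methoxyphenyl)methoxy]methyl}but-3-en-1-yn-1-yl)-2-{(E)-2-[(4-methoxyphenyl)methoxy]ethenyl}-2,6-dimethylcyclohexan-1-ol, via lithium acetylide 13 (not isolated)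
Conditions: 12, n-BuLi, THF, −78 °C; then 7, −78 to −20 °C
Reagents that add atoms: none
Why: 1,2-Addition of a lithium acetylide, which is too weakly basic to enolise the ketone. In 7 both methyl groups are equatorial and the enol ether arm is axial, so the slim nucleophile should attack axially, anti to that arm: the alkyne ends trans to the enol ether arm and cis to both methyl groups (C1 R).

Step 8
Reactants: 14 (1R,2R,6S)-1-(3-{[(4-methoxyphenyl)methoxy]methyl}but-3-en-1-yn-1-yl)-2-{(E)-2-[(4-methoxyphenyl)methoxy]ethenyl}-2,6-dimethylcyclohexan-1-ol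
Product: 15 (1S,2R,6S)-1-[(1E)-3-{[(4-methoxyphenyl)methoxy]methyl}buta-1,3-dien-1-yl]-2-{(E)-2-[(4-methoxyphenyl)methoxy]ethenyl}-2,6-dimethylcyclohexan-1-ol
Conditions: NaAlH2(OCH2CH2OMe)2, THF, 0 °C to rt; Rochelle salt work-up
Reagents that add atoms: none
Why: Hydroxyl-directed trans-hydroalumination of the propargylic alcohol and protonolysis give the (E)-alkene; the descriptor at C1 changes to S only because the priority of the arm drops. Enol ether, 1,1-disubstituted alkene and PMB ethers are inert to the aluminate.

Step 9
Reactants: 15 (1S,2R,6S)-1-[(1E)-3-{[(4-methoxyphenyl)methoxy]methyl}buta-1,3-dien-1-yl]-2-{(E)-2-[(4-methoxyphenyl)methoxy]ethenyl}-2,6-dimethylcyclohexan-1-ol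
Product: 18 (4S,5Z,7R,8S,9E)-5-[(tert-butyldimethylsilyl)oxy]-8,12-bis[(4-methoxyphenyl)methoxy]germacra-5,9,11(13)-triene, via potassium alkoxide 16 (not isolated), via potassium enolate 17 (not isolated)
Conditions: KN(SiMe3)2 (1.2 equiv), 18-crown-6, THF, −78 °C to rt; then TBSCl, −78 to 0 °C
Reagents that add atoms: tert-butyldimethylsilyl chloride, CC(C)(C)[Si](C)(C)Cl
Why: Deprotonation gives alkoxide 16, in which the ring bond C5–C10 (cyclohexanol C1–C2) is the central σ bond of a 3-oxido-1,5-diene C7=C6–C5(O−)–C10–C9=C8; the anionic oxy-Cope rearrangement ([3,3]-sigmatropic shift) forms C7–C8, breaks C5–C10 and gives the ten-membered enolate 17, which is silylated on oxygen. The closest known reaction type is the anionic oxy-Cope ring expansion of trans-1,2-dialkenylcyclohexanols to (E)-cyclodec-5-enones, a reaction that tolerates enol ether termini. Ring A is not closed end to end: it arises by four-atom ring expansion of the cyclohexane (C1–C5, C10) through a chair transition state fused trans-decalin-like to the cyclohexane chair, reached from the ring-flipped conformer of 15 with both alkenyl arms equatorial. C7 and C8 are set together: the two (E)-alkenes place the C11 unit and the OPMB group pseudo-equatorial, which gives the anti H7/H8 (trans-lactone) relationship, and the absolute sense is dictated by the carbinol and quaternary centres of 15, which are consumed (chirality transfer). The same chair fixes the geometry of the new C5=C6 enolate (ring-trans, 5Z) and of the C9=C10 alkene (E), on which the later face-selective oxidations depend; C4 is untouched because the enolate forms only toward C6. The step needs chair over boat and a concerted over a dissociative course: the trans arrangement of the arms allows only one chair, the alkoxyallyl anion that heterolysis would give is poorly stabilised, and the crown ether loosens the ion pair so that the shift should run at or below room temperature. Silylation at low temperature prevents proton transfer from the doubly allylic C7–H and installs the handle for C6 oxygenation.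

Step 10
Reactants: 18 (4S,5Z,7R,8S,9E)-5-[(tert-butyldimethylsilyl)oxy]-8,12-bis[(4-methoxyphenyl)methoxy]germacra-5,9,11(13)-triene
Product: 20 (4S,6S,7R,8R,9S,10S)-6-[(tert-butyldimethylsilyl)oxy]-9,10-epoxy-8,12-bis[(4-methoxyphenyl)methoxy]germacr-11(13)-en-5-one, via bis-epoxide 19 (not isolated)
Conditions: mCPBA (2.2 equiv), NaHCO3, CH2Cl2, −20 to 0 °C
Reagents that add atoms: 3-chloroperoxybenzoic acid, OOC(=O)c1cccc(Cl)c1
Why: One peracid does two oxidations: Rubottom oxidation of the silyl enol ether (epoxidation, ring opening, 1,4-silyl shift) gives the C6 silyloxy ketone, and Prilezhaev epoxidation converts the strained trisubstituted (E)-C9=C10 alkene. Both should occur on the outer (peripheral) faces of the crown conformer inherited from the chair transition state, where only H7 and H8 flank the π faces; this sets C6 (S), C9 (S) and C10 (S). The 1,1-disubstituted C11=C13 alkene is less electron-rich (allylic ether) and should react last.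

Step 11
Reactants: 20 (4S,6S,7R,8R,9S,10S)-6-[(tert-butyldimethylsilyl)oxy]-9,10-epoxy-8,12-bis[(4-methoxyphenyl)methoxy]germacr-11(13)-en-5-one
Product: 21 (4S,6S,7R,8R,9S,10R)-6-[(tert-butyldimethylsilyl)oxy]-9,10-dihydroxy-8,12-bis[(4-methoxyphenyl)methoxy]germacr-11(13)-en-5-one
Conditions: HClO4 (cat., aq.), THF/H2O 3:1, 0 °C
Reagents that add atoms: water, O
Why: Acid-catalysed epoxide hydrolysis: the tertiary C10–O bond is cleaved with inversion and C9–O is retained, so the net anti addition to the former (E)-alkene gives the (9S,10R)-diol. The C5 carbonyl oxygen lies over the inner face of C10 (these carbons were bonded in 15) and can assist through a bridged oxocarbenium ion, whose hydrolysis gives the same diol. Silyl and PMB ethers tolerate dilute acid at 0 °C.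

Step 12
Reactants: 21 (4S,6S,7R,8R,9S,10R)-6-[(tert-butyldimethylsilyl)oxy]-9,10-dihydroxy-8,12-bis[(4-methoxyphenyl)methoxy]germacr-11(13)-en-5-one; 22 angelic acid
Product: 24 (4S,6S,7R,8R,9S,10R)-9-angeloyloxy-6-[(tert-butyldimethylsilyl)oxy]-10-hydroxy-8,12-bis[(4-methoxyphenyl)methoxy]germacr-11(13)-en-5-one, via mixed anhydride 23 (not isolated)
Conditions: 22, 2,4,6-trichlorobenzoyl chloride, Et3N, toluene, rt; then 21, 75 °C
Reagents that add atoms: none
Why: Yamaguchi-type esterification through mixed anhydride 23 without DMAP, the conditions under which angelates are installed without Z to E isomerisation. C9–OH is the only acylable hydroxyl: C10–OH is tertiary and C6, C8 and C12 are protected.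

Step 13
Reactants: 24 (4S,6S,7R,8R,9S,10R)-9-angeloyloxy-6-[(tert-butyldimethylsilyl)oxy]-10-hydroxy-8,12-bis[(4-methoxyphenyl)methoxy]germacr-11(13)-en-5-one
Product: 25 (4S,6S,7R,8R,9S,10R)-9-angeloyloxy-6-[(tert-butyldimethylsilyl)oxy]-8,10,12-trihydroxygermacr-11(13)-en-5-one
Conditions: DDQ (2.5 equiv), CH2Cl2/pH 7 buffer 10:1, 0 °C to rt
Reagents that add atoms: none
Why: Oxidative cleavage of both PMB ethers (hydride abstraction, hydrolysis of the oxocarbenium ions); silyl ether, angelate and the alkenes are not affected, and the neutral medium disfavours acyl migration from C9 to C8.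

Step 14
Reactants: 25 (4S,6S,7R,8R,9S,10R)-9-angeloyloxy-6-[(tert-butyldimethylsilyl)oxy]-8,10,12-trihydroxygermacr-11(13)-en-5-one
Product: 28 (4S,6S,7R,8R,9S,10R)-9-angeloyloxy-6-[(tert-butyldimethylsilyl)oxy]-10-hydroxy-5-oxogermacr-11(13)-en-12,8-olide, via enal 26 (not isolated), via lactol 27 (not isolated)
Conditions: TEMPO (0.2 equiv), PhI(OAc)2 (2.5 equiv), CH2Cl2, rt
Reagents that add atoms: none
Why: Oxidative lactonisation with the oxoammonium system: the primary allylic C12 alcohol is oxidised to enal 26, C8–OH adds to give lactol 27, and a second oxidation gives the α-methylene lactone; secondary and tertiary hydroxyls react far more slowly. The trans ring fusion is already fixed at C7 and C8, and the silyl ether keeps C6–O from competing for C12.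

Step 15
Reactants: 28 (4S,6S,7R,8R,9S,10R)-9-angeloyloxy-6-[(tert-butyldimethylsilyl)oxy]-10-hydroxy-5-oxogermacr-11(13)-en-12,8-olide
Product: 29 (4S,6S,7S,8R,9S,10R)-9-angeloyloxy-6,10-dihydroxy-5-oxogermacr-11(13)-en-12,8-olide (target)
Conditions: HF·pyridine, pyridine, THF, 0 °C to rt
Reagents that add atoms: none
Why: Fluoride cleavage of the silyl ether under buffered, weakly acidic conditions, which avoid base-induced epimerisation at C4 and C6, acyl migration and translactonisation; no stereocentre is touched (the C7 descriptor returns to S only through the priority change).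

**Compound list**

1 | cis-2,6-dimethylcyclohexan-1-one (meso) | C[C@H]1CCC[C@@H](C)C1=O | starting material
2 | trimethyl{[(6S)-2,6-dimethylcyclohex-1-en-1-yl]oxy}silane | C[C@H]1CCCC(C)=C1O[Si](C)(C)C | intermediate
3 | (2R,6S)-2-(dimethoxymethyl)-2,6-dimethylcyclohexan-1-one | O=C1[C@@H](C)CCC[C@]1(C)C(OC)OC | intermediate (not isolated)
4 | (1R,3S)-1,3-dimethyl-2-oxocyclohexane-1-carbaldehyde | O=C1[C@@H](C)CCC[C@]1(C)C=O | intermediate
5 | (2R,6S)-2-[(E)-2-iodoethenyl]-2,6-dimethylcyclohexan-1-one | O=C1[C@@H](C)CCC[C@]1(C)/C=C/I | intermediate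
6 | (4-methoxyphenyl)methanol | COc1ccc(CO)cc1 | starting material
7 | (2R,6S)-2-{(E)-2-[(4-methoxyphenyl)methoxy]ethenyl}-2,6-dimethylcyclohexan-1-one | O=C1[C@@H](C)CCC[C@]1(C)/C=C/OCc2ccc(OC)cc2 | intermediate
8 | 2,3-dibromoprop-1-ene | C=C(Br)CBr | starting material
9 | 1-{[(2-bromoprop-2-en-1-yl)oxy]methyl}-4-methoxybenzene | C=C(Br)COCc1ccc(OC)cc1 | intermediate
10 | ethynyl(trimethyl)silane | C#C[Si](C)(C)C | starting material
11 | (3-{[(4-methoxyphenyl)methoxy]methyl}but-3-en-1-yn-1-yl)(trimethyl)silane | C=C(C#C[Si](C)(C)C)COCc1ccc(OC)cc1 | intermediate (not isolated)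
12 | 1-methoxy-4-{[(2-methylidenebut-3-yn-1-yl)oxy]methyl}benzene | C#CC(=C)COCc1ccc(OC)cc1 | intermediate
13 | lithium acetylide of 12 | [Li]C#CC(=C)COCc1ccc(OC)cc1 | intermediate (not isolated)
14 | (1R,2R,6S)-1-(3-{[(4-methoxyphenyl)methoxy]methyl}but-3-en-1-yn-1-yl)-2-{(E)-2-[(4-methoxyphenyl)methoxy]ethenyl}-2,6-dimethylcyclohexan-1-ol | O[C@]1(C#CC(=C)COCc2ccc(OC)cc2)[C@@H](C)CCC[C@]1(C)/C=C/OCc3ccc(OC)cc3 | intermediate
15 | (1S,2R,6S)-1-[(1E)-3-{[(4-methoxyphenyl)methoxy]methyl}buta-1,3-dien-1-yl]-2-{(E)-2-[(4-methoxyphenyl)methoxy]ethenyl}-2,6-dimethylcyclohexan-1-ol | O[C@]1(/C=C/C(=C)COCc2ccc(OC)cc2)[C@@H](C)CCC[C@]1(C)/C=C/OCc3ccc(OC)cc3 | intermediate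
16 | potassium alkoxide of 15 | [K+].[O-][C@]1(/C=C/C(=C)COCc2ccc(OC)cc2)[C@@H](C)CCC[C@]1(C)/C=C/OCc3ccc(OC)cc3 | intermediate (not isolated)
17 | potassium (4S,5Z,7R,8S,9E)-8,12-bis[(4-methoxyphenyl)methoxy]germacra-5,9,11(13)-trien-5-olate | [K+].C1C/C(C)=C/[C@H](OCc2ccc(OC)cc2)[C@@H](C(=C)COCc3ccc(OC)cc3)/C=C([O-])/[C@@H](C)C1 | intermediate (not isolated)
18 | (4S,5Z,7R,8S,9E)-5-[(tert-butyldimethylsilyl)oxy]-8,12-bis[(4-methoxyphenyl)methoxy]germacra-5,9,11(13)-triene | C1C/C(C)=C/[C@H](OCc2ccc(OC)cc2)[C@@H](C(=C)COCc3ccc(OC)cc3)/C=C(O[Si](C)(C)C(C)(C)C)/[C@@H](C)C1 | intermediate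
19 | (4S,5R,6S,7R,8R,9S,10S)-5-[(tert-butyldimethylsilyl)oxy]-5,6:9,10-diepoxy-8,12-bis[(4-methoxyphenyl)methoxy]germacr-11(13)-ene | C1C[C@]2(C)O[C@H]2[C@H](OCc3ccc(OC)cc3)[C@@H](C(=C)COCc4ccc(OC)cc4)[C@@H]5O[C@@]5(O[Si](C)(C)C(C)(C)C)[C@@H](C)C1 | intermediate (not isolated)
20 | (4S,6S,7R,8R,9S,10S)-6-[(tert-butyldimethylsilyl)oxy]-9,10-epoxy-8,12-bis[(4-methoxyphenyl)methoxy]germacr-11(13)-en-5-one | C1C[C@]2(C)O[C@H]2[C@H](OCc3ccc(OC)cc3)[C@@H](C(=C)COCc4ccc(OC)cc4)[C@H](O[Si](C)(C)C(C)(C)C)C(=O)[C@@H](C)C1 | intermediate
21 | (4S,6S,7R,8R,9S,10R)-6-[(tert-butyldimethylsilyl)oxy]-9,10-dihydroxy-8,12-bis[(4-methoxyphenyl)methoxy]germacr-11(13)-en-5-one | C1C[C@@](C)(O)[C@@H](O)[C@H](OCc2ccc(OC)cc2)[C@@H](C(=C)COCc3ccc(OC)cc3)[C@H](O[Si](C)(C)C(C)(C)C)C(=O)[C@@H](C)C1 | intermediate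
22 | angelic acid, (2Z)-2-methylbut-2-enoic acid | C/C=C(/C)C(=O)O | starting material
23 | (2Z)-2-methylbut-2-enoic 2,4,6-trichlorobenzoic anhydride | C/C=C(/C)C(=O)OC(=O)c1c(Cl)cc(Cl)cc1Cl | intermediate (not isolated)
24 | (4S,6S,7R,8R,9S,10R)-9-angeloyloxy-6-[(tert-butyldimethylsilyl)oxy]-10-hydroxy-8,12-bis[(4-methoxyphenyl)methoxy]germacr-11(13)-en-5-one | C1C[C@@](C)(O)[C@@H](OC(=O)/C(C)=C\C)[C@H](OCc2ccc(OC)cc2)[C@@H](C(=C)COCc3ccc(OC)cc3)[C@H](O[Si](C)(C)C(C)(C)C)C(=O)[C@@H](C)C1 | intermediate
25 | (4S,6S,7R,8R,9S,10R)-9-angeloyloxy-6-[(tert-butyldimethylsilyl)oxy]-8,10,12-trihydroxygermacr-11(13)-en-5-one | C1C[C@@](C)(O)[C@@H](OC(=O)/C(C)=C\C)[C@H](O)[C@@H](C(=C)CO)[C@H](O[Si](C)(C)C(C)(C)C)C(=O)[C@@H](C)C1 | intermediate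
26 | (4S,6S,7R,8R,9S,10R)-9-angeloyloxy-6-[(tert-butyldimethylsilyl)oxy]-8,10-dihydroxy-5-oxogermacr-11(13)-en-12-al | C1C[C@@](C)(O)[C@@H](OC(=O)/C(C)=C\C)[C@H](O)[C@@H](C(=C)C=O)[C@H](O[Si](C)(C)C(C)(C)C)C(=O)[C@@H](C)C1 | intermediate (not isolated)
27 | 12,8-lactol of 26 (both anomers at C12) | C=C1C(O)O[C@@H]2[C@@H]1[C@H](O[Si](C)(C)C(C)(C)C)C(=O)[C@@H](C)CCC[C@@](C)(O)[C@H]2OC(=O)/C(C)=C\C | intermediate (not isolated)
28 | (4S,6S,7R,8R,9S,10R)-9-angeloyloxy-6-[(tert-butyldimethylsilyl)oxy]-10-hydroxy-5-oxogermacr-11(13)-en-12,8-olide | C=C1C(=O)O[C@@H]2[C@@H]1[C@H](O[Si](C)(C)C(C)(C)C)C(=O)[C@@H](C)CCC[C@@](C)(O)[C@H]2OC(=O)/C(C)=C\C | intermediate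
29 | (4S,6S,7S,8R,9S,10R)-9-angeloyloxy-6,10-dihydroxy-5-oxogermacr-11(13)-en-12,8-olide (CNP0311008.1) | C=C1C(=O)O[C@@H]2[C@@H]1[C@H](O)C(=O)[C@@H](C)CCC[C@@](C)(O)[C@H]2OC(=O)/C(C)=C\C | target

**Step count and risk**

Total: 15 steps. Longest linear sequence: 13 steps (steps 1–4 and 7–15); steps 5 and 6 build the enyne arm.

Step 9 (key step). Most likely to go wrong: heterolysis of the C5–C10 bond of the alkoxide (a dissociative course) with loss of stereochemical fidelity, or proton transfer involving the doubly allylic C7–H before silylation. The reacting chair also carries two syn-axial methyl groups, which slows the concerted path and gives these side processes more time. Fallback: from 15 the same bond reorganisation is run in the neutral manifold, where no ion pair can separate. Heating 15 (1,2-dichlorobenzene, 190 °C, base-washed glass) should give the enol, which tautomerises to the ketone (4S,7R,8S,9E)-8,12-bis[(4-methoxyphenyl)methoxy]germacra-9,11(13)-dien-5-one F1. Kinetic deprotonation of F1 at the C6 methylene (KN(SiMe3)2, THF, −78 °C) and O-silylation with TBSCl should return to 18; the geometry of the regenerated enol ether would have to be checked against that required.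

Step 10. Most likely to go wrong: poor facial selectivity at C9=C10 because the (E)-alkene can turn through the ring once C5 is a ketone, or over-oxidation of C11=C13. Fallback: from 18 the two oxidations are separated and the second is put under catalyst control. One equivalent of dimethyldioxirane at −78 °C should convert only the enol ether into (4S,6S,7R,8S,9E)-6-[(tert-butyldimethylsilyl)oxy]-8,12-bis[(4-methoxyphenyl)methoxy]germacra-9,11(13)-dien-5-one F2. A Shi epoxidation of F2 (fructose-derived ketone of the matching antipode, KHSO5, pH 10.5 buffer, MeCN) then gives 20; this bulky chiral dioxirane discriminates against 1,1-disubstituted alkenes.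

Step 11. Most likely to go wrong: the cation-like C10 is intercepted across the ring (1,5-hydride shift from C6–H, attack by the enol of the C5 ketone) or loses a proton, instead of being captured with inversion.

Step 12. Most likely to go wrong: slow acylation of the hindered C9–OH, and Z to E isomerisation of the acyl donor on prolonged heating. Fallback: from 21 the angelate double bond is built on the ester. Carbodiimide coupling with 2-[bis(2,2,2-trifluoroethoxy)phosphoryl]propanoic acid gives (4S,6S,7R,8R,9S,10R)-9-{2-[bis(2,2,2-trifluoroethoxy)phosphoryl]propanoyloxy}-6-[(tert-butyldimethylsilyl)oxy]-10-hydroxy-8,12-bis[(4-methoxyphenyl)methoxy]germacr-11(13)-en-5-one F3. A Still–Gennari olefination of F3 with acetaldehyde (KN(SiMe3)2, 18-crown-6, THF, −78 °C) gives the (Z)-ester 24.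

Step 2. Most likely to go wrong: insufficient anti selectivity of the small cationic electrophile at the quaternary carbon. The minor diastereomer is harmful because its epimerisation at the tertiary α-carbon would give the enantiomer of 4, so it must be removed and not equilibrated. Fallback: from 2 the quaternary centre is set by a ligand-controlled Tsuji allylation (Pd2(dba)3, tert-butyl-PHOX ligand of the antipode that reinforces anti attack, diallyl carbonate, Bu4N[Ph3SiF2]) to give (2R,6S)-2,6-dimethyl-2-(prop-2-en-1-yl)cyclohexan-1-one F4. Double-bond migration with RuHCl(CO)(PPh3)3 gives (2R,6S)-2,6-dimethyl-2-[(1E)-prop-1-en-1-yl]cyclohexan-1-one F5, and ozonolysis of F5 (O3, CH2Cl2, −78 °C; PPh3) gives 4.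

**Further compounds**

F1 | step 9 | (4S,7R,8S,9E)-8,12-bis[(4-methoxyphenyl)methoxy]germacra-9,11(13)-dien-5-one | C1C/C(C)=C/[C@H](OCc2ccc(OC)cc2)[C@@H](C(=C)COCc3ccc(OC)cc3)CC(=O)[C@@H](C)C1
F2 | step 10 | (4S,6S,7R,8S,9E)-6-[(tert-butyldimethylsilyl)oxy]-8,12-bis[(4-methoxyphenyl)methoxy]germacra-9,11(13)-dien-5-one | C1C/C(C)=C/[C@H](OCc2ccc(OC)cc2)[C@@H](C(=C)COCc3ccc(OC)cc3)[C@H](O[Si](C)(C)C(C)(C)C)C(=O)[C@@H](C)C1
F3 | step 12 | (4S,6S,7R,8R,9S,10R)-9-{2-[bis(2,2,2-trifluoroethoxy)phosphoryl]propanoyloxy}-6-[(tert-butyldimethylsilyl)oxy]-10-hydroxy-8,12-bis[(4-methoxyphenyl)methoxy]germacr-11(13)-en-5-one (both epimers at the phosphonate carbon) | C1C[C@@](C)(O)[C@@H](OC(=O)C(C)P(=O)(OCC(F)(F)F)OCC(F)(F)F)[C@H](OCc2ccc(OC)cc2)[C@@H](C(=C)COCc3ccc(OC)cc3)[C@H](O[Si](C)(C)C(C)(C)C)C(=O)[C@@H](C)C1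
F4 | step 2 | (2R,6S)-2,6-dimethyl-2-(prop-2-en-1-yl)cyclohexan-1-one | O=C1[C@@H](C)CCC[C@]1(C)CC=C
F5 | step 2 | (2R,6S)-2,6-dimethyl-2-[(1E)-prop-1-en-1-yl]cyclohexan-1-one | O=C1[C@@H](C)CCC[C@]1(C)/C=C/C
A1 | alternative 1 | methyl (2Z)-11-angeloyloxy-2-(bromomethyl)-4-[(tert-butyldimethylsilyl)oxy]-6,10-dimethyl-5,12-dioxo-10-[(triethylsilyl)oxy]dodec-2-enoate, target configuration at the carbons that become C4, C6, C9 and C10 | COC(=O)/C(CBr)=C/[C@H](O[Si](C)(C)C(C)(C)C)C(=O)[C@@H](C)CCC[C@@](C)(O[Si](CC)(CC)CC)[C@@H](OC(=O)/C(C)=C\C)C=O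
A2 | alternative 2 | 2,3-seco diene: trans-disubstituted α-methylene-γ-butyrolactone carrying the C9–C10–C1–C2 allyl carbinol chain on C8 and the C6–C5–C4–C3 vinyl ketone chain on C7 | C=C1C(=O)O[C@@H]([C@H](OC(=O)/C(C)=C\C)[C@](C)(O)CC=C)[C@@H]1[C@H](O[Si](C)(C)C(C)(C)C)C(=O)[C@@H](C)C=C
A3 | alternative 3 | 9-angeloyloxy-6-[(tert-butyldimethylsilyl)oxy]-14-noreudesma-5(10),11(13)-dien-12,8-olide | C=C1C(=O)O[C@@H]2[C@@H]1[C@H](O[Si](C)(C)C(C)(C)C)C3=C(CCC[C@@H]3C)[C@H]2OC(=O)/C(C)=C\C
A4 | alternative 3 | 9-angeloyloxy-6-[(tert-butyldimethylsilyl)oxy]-5,10-dioxo-14-norgermacr-11(13)-en-12,8-olide | C=C1C(=O)O[C@@H]2[C@@H]1[C@H](O[Si](C)(C)C(C)(C)C)C(=O)[C@@H](C)CCCC(=O)[C@H]2OC(=O)/C(C)=C\C
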